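The rate constants are made up; the run is a simulation.

Take 20 mM of solid substrate and 24.0 mM of partner, and ask what the partner's amount can buy.

solid substrate 20 mM; partner 24.0 mM; time 20 h

    solid substrate ⇌ dissolved substrate, rate k1*(cs1 - [dissolved substrate]) while solid is left; crystals form when [dissolved substrate] > cs1 (cs1 = 16 mM, k1 = 4.4 × 10⁻⁴ /s)
    dissolved substrate + partner → target (k2 = 0.0062 /M/s)
    solid product ⇌ target, rate k3*(cs3 - [target]) while solid is left; crystals form when [target] > cs3 (cs3 = 6.6 mM, k3 = 0.0031 /s)
    solid substrate + target → side product (k4 = 0.0089 /M/s)
    2 solid substrate → self-condensation product (k5 = 3.2 × 10⁻⁶ /M/s)
    partner → decomposed reagent (k6 = 4.7 × 10⁻⁵ /s)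

- percent here means solid substrate units held: one side product or self-condensation product counts as two
- what is said of target includes solid product
- a step written with two of one species runs at k times the square of its concentration and takes two of it each time
- solid substrate, solid product is a solid; its amount is given per volume of the solution
- at the start none of the solid substrate is in solution
- dissolved substrate means what is dissolved; the solid is not counted in it
- run time (flask): 20 h

- how much target and solid product together there is at 20 h, in percent of the solid substrate charged
- concentration of dissolved substrate in solution at 20 h, in percent of saturation

**The split.** Write A for dissolved substrate and B for partner. Turn the constants into times: partner decomposes with a half-life of 4.1 h, which is shorter than the run, and decomposition by itself leaves 3.39% at 20 h. So reckon the partner to its end. Coupling goes at kc·A·B and decomposition at kd·B, with kc and kd their constants, so B cancels from their ratio. That ratio, a selectivity factor, is A/C, where C = kd/kc = 7.58 mM is the break-even concentration, the dissolved substrate at which partner divides evenly between target and decomposed reagent.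

**The balance.** Integrate the split from a pool S down to a final A: partner used = S − A + C·ln(S/A). Put S = 20 mM, as if dissolving were instant, and take one Newton step from S divided by 3: A = 5.57 mM.

**Side loss.** Dissolving at its fastest, the solid lasts about 0.789 h. Take mean levels of 10.0 mM for solid and dissolved substrate over that time: reckon target at about 4.23 mM, and the side step at about 0.534 mM of solid and the same of target. Commit: y = 66.8%, sat = 34.8%.

**The weak link.** Instant dissolving is the weak assumption. Reckon instead that dissolved substrate trails by a lag τ = 1/k, with k the dissolution coefficient, here 0.631 h, shorter than the partner's half-life. Charge that lag to decomposition: take B as 21.6 mM, with S = 19.5 mM. Then A = 6.37 mM, y = 62.8%, sat = 39.8%.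

The forecast says 62% and 40%, and that, once the solid has dissolved, the partner “then runs out, mostly by its own decomposition”. The simulation gives 62.1% and 39.9%.

**At rest.** At 20 h this flask keeps 0.12% of its partner, and A = 6.39 mM is below C. In this flask at 20 h, partner goes to target at 0.84 of its rate of decomposition. At 200 h, y stands at 62.2%, a change of 0.100 percentage points, with dissolved substrate at 31.9% of the charge. Put 41 mM of partner into the balance instead: take B as 36.8 mM, and a Newton step from S divided by 10 leaves 7.82% of the charge as dissolved substrate. That neighbour flask holds 8.1% of its charged substrate, solid or dissolved, at 20 h, with y at 85.1%.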